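**Plan**
1. Retrosynthesis: the C6 acetate, the C5 hydroxyl and the methyl ester come off first. On the five-membered ring (C5–C6–C7 of the cyclopenta[c]pyridin-7-one) the C5 carboxyl carbon and the C6 oxygen sit on the same face, so the two adjacent fully substituted carbons can be bridged as a cis-fused β-lactone, C5–C(=O)–O–C6.
2. This tricyclic lactone is cut at the C5–C6 bond and at the lactone C–O bond to a pyridin-4-ylacetic acid with a 2-oxopropanoyl group on the neighbouring ring carbon. The acid is cut at C7–C6 (amide plus 1-ethoxyvinyllithium), at C5–CO2 (carboxylation of the 4-methyl group) and at C3–C1' (Suzuki coupling).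
3. Forward: dienyl boronate from (S)-2-methylbutan-1-ol; the pyridine core is taken to the amide/acetate, coupled, acylated and unmasked; one operation then closes the cyclopentanone and, directly after it, the β-lactone; C5 hydroxylation, lactone methanolysis and C6 acetylation finish the route.
4. Stereochemistry: C5' from the chiral pool; both E alkenes from olefinations; C5 and C6 from the chiral isothiourea (absolute) and the obligatory cis ring fusion (relative); the C5 hydroxyl replaces hydrogen with retention because the lactone cannot be trans-fused.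

Key step: step 10

Remark: ring atoms are numbered as in cyclopenta[c]pyridine (C1, N2, C3, C4, C4a, C5, C6, C7, C7a) and the side chain as C1'–C7'; the catalyst enantiomer is assigned from the usual model (electrophile anti to the pseudo-axial C2-phenyl of the O···S-locked Z-enolate), and its mirror image would be used if the sense proved opposite.

**Step 1**
Reactants: 1 (S)-2-methylbutan-1-ol
Product: 3 ethyl (S,E)-2,4-dimethylhex-2-enoate, via (S)-2-methylbutanal 2 (not isolated)
Conditions: TEMPO (10 mol %), PhI(OAc)2, CH2Cl2, rt; then Ph3P=C(CH3)CO2Et, rt → 40 °C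
Reagents that add atoms: ethyl 2-(triphenylphosphoranylidene)propanoate, CCOC(=O)C(C)=P(c1ccccc1)(c1ccccc1)c1ccccc1
Why: Base-free TEMPO/PhI(OAc)2 oxidation followed at once by a Wittig reaction with the stabilized α-methyl ylide should give the (E)-trisubstituted enoate before the chiral-pool stereocenter of aldehyde 2 can enolize.

**Step 2**
Reactants: 3 ethyl (S,E)-2,4-dimethylhex-2-enoate
Product: 4 (S,E)-2,4-dimethylhex-2-en-1-ol
Conditions: i-Bu2AlH (2.2 equiv), CH2Cl2, −78 → 0 °C; aq. potassium sodium tartrate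
Reagents that add atoms: none
Why: 1,2-Reduction of the enoate by the aluminium hydride (ester to allylic alcohol) leaves alkene geometry and the stereocenter untouched.

**Step 3**
Reactants: 4 (S,E)-2,4-dimethylhex-2-en-1-ol
Product: 5 (S,E)-2,4-dimethylhex-2-enal
Conditions: MnO2 (activated, excess), CH2Cl2, rt
Reagents that add atoms: none
Why: Allylic oxidation with MnO2 is neutral and selective for the allylic alcohol, so neither E/Z isomerization nor epimerization at the γ-carbon is expected.

**Step 4**
Reactants: 5 (S,E)-2,4-dimethylhex-2-enal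
Product: 6 2-[(1E,3E,5S)-3,5-dimethylhepta-1,3-dien-1-yl]-4,4,5,5-tetramethyl-1,3,2-dioxaborolane
Conditions: CH2(Bpin)2 (1.2 equiv), lithium 2,2,6,6-tetramethylpiperidide (LiTMP, 1.1 equiv), THF, 0 °C; then 5, −78 °C → rt; aq. NH4Cl
Reagents that add atoms: bis(4,4,5,5-tetramethyl-1,3,2-dioxaborolan-2-yl)methane, CC1(C)OB(CB2OC(C)(C)C(C)(C)O2)OC1(C)C
Why: In this boron–Wittig olefination the α-boryl carbanion (formed with the amide base as limiting reagent, so no free base meets the enal) adds to the aldehyde and syn B–O elimination should give the trans-alkenyl boronate, setting the C1'=C2' E geometry.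

**Step 5**
Reactants: 7 methyl 6-chloro-4-methylnicotinate
Product: 8 6-chloro-N-methoxy-N,4-dimethylpyridine-3-carboxamide
Conditions: MeNH(OMe)·HCl, i-PrMgCl, THF, −20 → 0 °C
Reagents that add atoms: N,O-dimethylhydroxylamine hydrochloride, CNOC.Cl
Why: Aminolysis of the methyl ester by the chloromagnesium amide of N,O-dimethylhydroxylamine (Weinreb amide formation) is fast at low temperature and should spare the 2-chloropyridine.

**Step 6**
Reactants: 8 6-chloro-N-methoxy-N,4-dimethylpyridine-3-carboxamide
Product: 9 tert-butyl 2-[2-chloro-5-[methoxy(methyl)carbamoyl]pyridin-4-yl]acetate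
Conditions: lithium diisopropylamide (LDA, 2.2 equiv), THF, −78 °C; Boc2O (1.05 equiv), −78 °C; aq. NH4Cl
Reagents that add atoms: di-tert-butyl dicarbonate, CC(C)(C)OC(=O)OC(=O)OC(C)(C)C
Why: Lateral lithiation of the 4-methyl group (acidified by the para ring nitrogen, the chlorine and the ortho amide) should outrun attack on the N-methoxy amide at −78 °C, and C-acylation of the picolyl anion by Boc2O gives the acetate, which the second equivalent of base stores as its enolate so that it is not acylated twice.

**Step 7**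
Reactants: 9 tert-butyl 2-[2-chloro-5-[methoxy(methyl)carbamoyl]pyridin-4-yl]acetate; 6 2-[(1E,3E,5S)-3,5-dimethylhepta-1,3-dien-1-yl]-4,4,5,5-tetramethyl-1,3,2-dioxaborolane
Product: 10 tert-butyl 2-[2-[(1E,3E,5S)-3,5-dimethylhepta-1,3-dien-1-yl]-5-[methoxy(methyl)carbamoyl]pyridin-4-yl]acetate
Conditions: Pd(dppf)Cl2 (5 mol %; dppf = 1,1'-bis(diphenylphosphino)ferrocene), K3PO4, 1,4-dioxane/H2O, 80 °C
Reagents that add atoms: none
Why: Suzuki–Miyaura coupling at the activated 2-chloropyridine carbon proceeds with retention of the boronate geometry, and the tert-butyl ester and N-methoxy amide tolerate aqueous K3PO4.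

**Step 8**
Reactants: 10 tert-butyl 2-[2-[(1E,3E,5S)-3,5-dimethylhepta-1,3-dien-1-yl]-5-[methoxy(methyl)carbamoyl]pyridin-4-yl]acetate; 11 ethyl vinyl ether
Product: 12 tert-butyl 2-[2-[(1E,3E,5S)-3,5-dimethylhepta-1,3-dien-1-yl]-5-(2-ethoxyprop-2-enoyl)pyridin-4-yl]acetate
Conditions: 11, t-BuLi, THF, −78 → 0 °C (1-ethoxyvinyllithium, 2 equiv); separately 10, LiN(SiMe3)2 (1.05 equiv), THF, −78 °C; combine at −78 °C; AcOH at −78 °C, then pH 7 phosphate buffer
Reagents that add atoms: none
Why: With the acidic acetate arm first stored as its lithium enolate (which also makes the dienylpyridine too electron-rich for carbolithiation), 1-ethoxyvinyllithium should add once to the ortho-twisted N-methoxy amide to give a chelated tetrahedral intermediate that collapses to the α-ethoxy enone only on the cold acidic quench (Weinreb ketone synthesis with an acyl-anion equivalent).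

**Step 9**
Reactants: 12 tert-butyl 2-[2-[(1E,3E,5S)-3,5-dimethylhepta-1,3-dien-1-yl]-5-(2-ethoxyprop-2-enoyl)pyridin-4-yl]acetate
Product: 14 2-[2-[(1E,3E,5S)-3,5-dimethylhepta-1,3-dien-1-yl]-5-(2-oxopropanoyl)pyridin-4-yl]acetic acid, via diketone tert-butyl ester 13 (not isolated)
Conditions: 1 M aq. HCl, THF, rt; concentrate; TFA/CH2Cl2 (1:3), 0 °C → rt; evaporate with toluene below 25 °C, use at once as the trifluoroacetate salt
Reagents that add atoms: water, O
Why: Acid hydrolysis of the enol ether unveils the methyl ketone of the 1,2-diketone and TFA then cleaves the tert-butyl ester through the tert-butyl cation, while the protonated pyridine shields the diene and the absence of base prevents both a premature aldol and loss of CO2 from the pyridylacetic acid.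

**Step 10**
Reactants: 14 2-[2-[(1E,3E,5S)-3,5-dimethylhepta-1,3-dien-1-yl]-5-(2-oxopropanoyl)pyridin-4-yl]acetic acid
Product: 16 cis-fused tricyclic β-lactone, i.e. the lactone of (5S,6S)-3-[(1E,3E,5S)-3,5-dimethylhepta-1,3-dien-1-yl]-6-hydroxy-6-methyl-7-oxo-6,7-dihydro-5H-cyclopenta[c]pyridine-5-carboxylic acid closed from the C5 carboxyl to the C6 oxygen (C5–H, C6–CH3), via mixed pivalic anhydride 15 (not isolated)
Conditions: t-BuCOCl (1.1 equiv), i-Pr2NEt (2.1 equiv, just enough for the salt and the acid), CH2Cl2, −40 °C; then (2S,3R)-HyperBTM [(2S,3R)-3-isopropyl-2-phenyl-3,4-dihydro-2H-benzo[4,5]thiazolo[3,2-a]pyrimidine, 20 mol %], i-Pr2NEt (1.5 equiv, slow addition), −40 → 0 °C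
Reagents that add atoms: none
Why: Pivaloyl chloride turns the acid into mixed anhydride 15, which acylates the isothiourea, and deprotonation of the acylammonium by i-Pr2NEt gives a (Z)-configured C1-ammonium enolate whose oxygen is held syn to the catalyst sulfur. The reaction is a nucleophile-catalysed aldol-lactonization of a keto acid, the intramolecular counterpart of isothiourea-catalysed formal [2+2] additions of arylacetic acids to activated ketones. The cyclopentanone closes by a 5-(enolexo)-exo-trig aldol of the enolate carbon (C5) onto the methyl ketone carbonyl (C6), and the β-lactone by 4-exo-trig attack of the new tertiary alkoxide on the acylammonium carbonyl, which releases the catalyst. C5 is set by the catalyst, since the ketone should approach the enolate face opposite the pseudo-axial C2-phenyl group, which for the (2S)-configured catalyst is expected to give (5S); C6 follows from C5 because only the aldolate with oxygen cis to the acyl group can lactonize, the other reverting by retro-aldol. Chemoselectivity between the two ketones is secured by ring size, as attack on the aryl ketone would need a four-membered carbocycle, and the 1,2-dicarbonyl makes the methyl ketone electrophilic enough for a ketone aldol. The racemic path through the free enolate of 15 is held back by forming 15 without excess base and by feeding the second portion of amine slowly at −40 °C with the catalyst already present.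

**Step 11**
Reactants: 16 cis-fused tricyclic β-lactone (5S,6S)
Product: 17 (5R,6S)-5-hydroxy β-lactone, i.e. lactone 16 with the C5 hydrogen replaced by hydroxyl on the same face
Conditions: KN(SiMe3)2 (1.05 equiv), THF, −78 °C; 2-(phenylsulfonyl)-3-phenyloxaziridine (1.5 equiv), −78 °C; AcOH quench at −78 °C
Reagents that add atoms: 2-(phenylsulfonyl)-3-phenyloxaziridine, O=S(=O)(N1OC1c1ccccc1)c1ccccc1
Why: The ring-fusion C5–H is acidified by the lactone carbonyl, the pyridin-4-yl ring and the ortho acyl group, so its potassium enolate should form with one equivalent of base and be oxidized by the N-sulfonyloxaziridine (Davis hydroxylation), and because a trans-fused bicyclo[3.2.0] lactone cannot exist the oxygen must enter on the face the hydrogen left, giving (5R) with retention.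

**Step 12**
Reactants: 17 (5R,6S)-5-hydroxy β-lactone
Product: 18 (5R,6S)-5-[(tert-butyldimethylsilyl)oxy] β-lactone
Conditions: t-BuMe2SiOTf, 2,6-lutidine, CH2Cl2, 0 °C → rt
Reagents that add atoms: tert-butyldimethylsilyl trifluoromethanesulfonate, CC(C)(C)[Si](C)(C)OS(=O)(=O)C(F)(F)F
Why: Silyl triflate protection of the only free (tertiary, convex-face) hydroxyl marks the C5 oxygen while the C6 oxygen is still tied up in the lactone.

**Step 13**
Reactants: 18 (5R,6S)-5-[(tert-butyldimethylsilyl)oxy] β-lactone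
Product: 19 methyl (5R,6S)-5-[(tert-butyldimethylsilyl)oxy]-3-[(1E,3E,5S)-3,5-dimethylhepta-1,3-dien-1-yl]-6-hydroxy-6-methyl-7-oxo-6,7-dihydro-5H-cyclopenta[c]pyridine-5-carboxylate
Conditions: HCl (1.25 M in MeOH), 0 °C → rt; NaHCO3 work-up
Reagents that add atoms: methanol, CO
Why: Acid-catalysed methanolysis of the strained β-lactone by acyl–oxygen cleavage should give the methyl ester and free the C6 hydroxyl with retention (ionization at C6 is disfavoured next to the ketone), and acid is chosen over base so that no C6 alkoxide forms that could start a retro-aldol.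

**Step 14**
Reactants: 19 methyl (5R,6S)-5-silyloxy-6-hydroxy ester
Product: 20 methyl (5R,6S)-6-acetoxy-5-[(tert-butyldimethylsilyl)oxy]-3-[(1E,3E,5S)-3,5-dimethylhepta-1,3-dien-1-yl]-6-methyl-7-oxo-6,7-dihydro-5H-cyclopenta[c]pyridine-5-carboxylate
Conditions: Ac2O, DMAP, pyridine, rt → 40 °C
Reagents that add atoms: acetic anhydride, CC(=O)OC(C)=O
Why: DMAP-catalysed acyl transfer acetylates the tertiary α-ketol hydroxyl, which is the only free hydroxyl left.

**Step 15**
Reactants: 20 methyl (5R,6S)-6-acetoxy-5-silyloxy ester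
Product: 21 methyl (5R,6S)-6-acetoxy-3-[(1E,3E,5S)-3,5-dimethylhepta-1,3-dien-1-yl]-5-hydroxy-6-methyl-7-oxo-6,7-dihydro-5H-cyclopenta[c]pyridine-5-carboxylate (CNP0483502.1)
Conditions: HF·pyridine, THF, 0 °C → rt
Reagents that add atoms: none
Why: Fluoride-driven Si–O cleavage under mildly acidic conditions (desilylation) should leave the tertiary acetate, the methyl ester and the base-sensitive β-hydroxy ketone array intact.

**Compound list**
1 | (S)-2-methylbutan-1-ol | CC[C@H](C)CO | starting material
2 | (S)-2-methylbutanal | CC[C@H](C)C=O | intermediate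
3 | ethyl (S,E)-2,4-dimethylhex-2-enoate | CC[C@H](C)/C=C(C)/C(=O)OCC | intermediate
4 | (S,E)-2,4-dimethylhex-2-en-1-ol | CC[C@H](C)/C=C(C)/CO | intermediate
5 | (S,E)-2,4-dimethylhex-2-enal | CC[C@H](C)/C=C(C)/C=O | intermediate
6 | 2-[(1E,3E,5S)-3,5-dimethylhepta-1,3-dien-1-yl]-4,4,5,5-tetramethyl-1,3,2-dioxaborolane | CC[C@H](C)/C=C(C)/C=C/B1OC(C)(C)C(C)(C)O1 | intermediate
7 | methyl 6-chloro-4-methylnicotinate | COC(=O)c1cnc(Cl)cc1C | starting material
8 | 6-chloro-N-methoxy-N,4-dimethylpyridine-3-carboxamide | CON(C)C(=O)c1cnc(Cl)cc1C | intermediate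
9 | tert-butyl 2-[2-chloro-5-[methoxy(methyl)carbamoyl]pyridin-4-yl]acetate | CON(C)C(=O)c1cnc(Cl)cc1CC(=O)OC(C)(C)C | intermediate
10 | tert-butyl 2-[2-[(1E,3E,5S)-3,5-dimethylhepta-1,3-dien-1-yl]-5-[methoxy(methyl)carbamoyl]pyridin-4-yl]acetate | CC[C@H](C)/C=C(C)/C=C/c1cc(CC(=O)OC(C)(C)C)c(cn1)C(=O)N(C)OC | intermediate
11 | ethyl vinyl ether | C=COCC | starting material
12 | tert-butyl 2-[2-[(1E,3E,5S)-3,5-dimethylhepta-1,3-dien-1-yl]-5-(2-ethoxyprop-2-enoyl)pyridin-4-yl]acetate | CC[C@H](C)/C=C(C)/C=C/c1cc(CC(=O)OC(C)(C)C)c(cn1)C(=O)C(=C)OCC | intermediate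
13 | tert-butyl 2-[2-[(1E,3E,5S)-3,5-dimethylhepta-1,3-dien-1-yl]-5-(2-oxopropanoyl)pyridin-4-yl]acetate | CC[C@H](C)/C=C(C)/C=C/c1cc(CC(=O)OC(C)(C)C)c(cn1)C(=O)C(C)=O | intermediate
14 | 2-[2-[(1E,3E,5S)-3,5-dimethylhepta-1,3-dien-1-yl]-5-(2-oxopropanoyl)pyridin-4-yl]acetic acid | CC[C@H](C)/C=C(C)/C=C/c1cc(CC(=O)O)c(cn1)C(=O)C(C)=O | intermediate
15 | 2,2-dimethylpropanoic 2-[2-[(1E,3E,5S)-3,5-dimethylhepta-1,3-dien-1-yl]-5-(2-oxopropanoyl)pyridin-4-yl]acetic anhydride | CC[C@H](C)/C=C(C)/C=C/c1cc(CC(=O)OC(=O)C(C)(C)C)c(cn1)C(=O)C(C)=O | intermediate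
16 | cis-fused β-lactone of (5S,6S)-3-[(1E,3E,5S)-3,5-dimethylhepta-1,3-dien-1-yl]-6-hydroxy-6-methyl-7-oxo-6,7-dihydro-5H-cyclopenta[c]pyridine-5-carboxylic acid | CC[C@H](C)/C=C(C)/C=C/c1cc2c(cn1)C(=O)[C@@]3(C)OC(=O)[C@@H]23 | intermediate
17 | cis-fused β-lactone of (5R,6S)-3-[(1E,3E,5S)-3,5-dimethylhepta-1,3-dien-1-yl]-5,6-dihydroxy-6-methyl-7-oxo-6,7-dihydro-5H-cyclopenta[c]pyridine-5-carboxylic acid (C5–OH free) | CC[C@H](C)/C=C(C)/C=C/c1cc2c(cn1)C(=O)[C@@]3(C)OC(=O)[C@@]23O | intermediate
18 | 5-O-tert-butyldimethylsilyl ether of lactone 17 (5R,6S) | CC[C@H](C)/C=C(C)/C=C/c1cc2c(cn1)C(=O)[C@@]3(C)OC(=O)[C@@]23O[Si](C)(C)C(C)(C)C | intermediate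
19 | methyl (5R,6S)-5-[(tert-butyldimethylsilyl)oxy]-3-[(1E,3E,5S)-3,5-dimethylhepta-1,3-dien-1-yl]-6-hydroxy-6-methyl-7-oxo-6,7-dihydro-5H-cyclopenta[c]pyridine-5-carboxylate | CC[C@H](C)/C=C(C)/C=C/c1cc2c(cn1)C(=O)[C@@](C)(O)[C@@]2(O[Si](C)(C)C(C)(C)C)C(=O)OC | intermediate
20 | methyl (5R,6S)-6-acetoxy-5-[(tert-butyldimethylsilyl)oxy]-3-[(1E,3E,5S)-3,5-dimethylhepta-1,3-dien-1-yl]-6-methyl-7-oxo-6,7-dihydro-5H-cyclopenta[c]pyridine-5-carboxylate | CC[C@H](C)/C=C(C)/C=C/c1cc2c(cn1)C(=O)[C@@](C)(OC(C)=O)[C@@]2(O[Si](C)(C)C(C)(C)C)C(=O)OC | intermediate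
21 | methyl (5R,6S)-6-acetoxy-3-[(1E,3E,5S)-3,5-dimethylhepta-1,3-dien-1-yl]-5-hydroxy-6-methyl-7-oxo-6,7-dihydro-5H-cyclopenta[c]pyridine-5-carboxylate | CC[C@H](C)/C=C(C)/C=C/c1cc2c(cn1)C(=O)[C@@](C)(OC(C)=O)[C@@]2(O)C(=O)OC | target

**Step count**
Total: 15 steps. Longest linear sequence: 13 steps (steps 1–4 and 7–15, from 1); the pyridine branch (steps 5 and 6) joins at step 7.

**Steps most likely to fail**

Step 10 (key step). The mixed anhydride 15 may be enolized by free amine before it reaches the catalyst, which would close the rings without enantiocontrol. The pyridin-4-ylacetic acid may also lose CO2 during handling, or facial discrimination at the crowded enolate may be poor. The fallback separates bond formation from lactonization and never handles a free keto acid. It sets out from 12: hydrolysis of the enol ether alone (1 M HCl, THF) allows 13 to be isolated. A chiral bifunctional Brønsted-base catalyst (a quinidine- or quinine-derived squaramide, the pseudoenantiomer being chosen for the required ketone face) would then close the C5–C6 bond by intramolecular aldol addition to give tert-butyl (5S,6S)-3-[(1E,3E,5S)-3,5-dimethylhepta-1,3-dien-1-yl]-6-hydroxy-6-methyl-7-oxo-6,7-dihydro-5H-cyclopenta[c]pyridine-5-carboxylate F1. TFA would cleave the ester to the hydroxy acid F2. Carboxyl activation with benzenesulfonyl chloride in pyridine at 0 °C would close the β-lactone; C5 epimerizes easily and only the cis acid can lactonize, so both C5 epimers should converge. The route is rejoined at 16.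

Step 11. The strained ring-fusion enolate may form slowly. The lactone may also open, by attack of the base at the carbonyl, by β-elimination, or by retro-aldol of the product alkoxide before the cold quench. The fallback hydroxylates an unstrained ester enolate instead and sets out from 16. Acid methanolysis (HCl, MeOH) would give methyl (5S,6S)-6-hydroxy ester F3. Et3SiOTf/2,6-lutidine would give the 6-O-triethylsilyl ether F4. KN(SiMe3)2 and the same oxaziridine should then deliver oxygen to the enolate face anti to the bulky silyloxy group (cis to the C6 methyl), giving the (5R)-5-hydroxy compound F5. t-BuMe2SiOTf would give the bis-silyl ether F6. Selective removal of the more labile triethylsilyl group (HF·pyridine, 0 °C) returns to the route at 19.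

Step 8. Addition of the vinyllithium to the amide may be slowed by the neighbouring enolate. Alternatively, the liberated enone may be trapped by the acidic acetate arm in a six-membered Michael closure during work-up. The fallback installs the masked diketone before the arm and sets out from 8. 1-Ethoxyvinyllithium would add to this arm-free amide to give 1-(6-chloro-4-methylpyridin-3-yl)-2-ethoxyprop-2-en-1-one F7. Ethanol, HC(OEt)3 and catalytic camphorsulfonic acid would convert the enol ether into the diethyl ketal F8, which removes the Michael acceptor. Lateral lithiation with LDA and Boc2O would give the tert-butyl acetate F9. Suzuki coupling with 6 under the conditions of step 7 would give the dienyl ketal ester F10. Aqueous TFA would cleave ketal and tert-butyl ester together, returning to the route at 14.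

**Further compounds**
F1 | step 10 | tert-butyl (5S,6S)-3-[(1E,3E,5S)-3,5-dimethylhepta-1,3-dien-1-yl]-6-hydroxy-6-methyl-7-oxo-6,7-dihydro-5H-cyclopenta[c]pyridine-5-carboxylate | CC[C@H](C)/C=C(C)/C=C/c1cc2c(cn1)C(=O)[C@@](C)(O)[C@H]2C(=O)OC(C)(C)C
F2 | step 10 | (5S,6S)-3-[(1E,3E,5S)-3,5-dimethylhepta-1,3-dien-1-yl]-6-hydroxy-6-methyl-7-oxo-6,7-dihydro-5H-cyclopenta[c]pyridine-5-carboxylic acid | CC[C@H](C)/C=C(C)/C=C/c1cc2c(cn1)C(=O)[C@@](C)(O)[C@H]2C(=O)O
F3 | step 11 | methyl (5S,6S)-3-[(1E,3E,5S)-3,5-dimethylhepta-1,3-dien-1-yl]-6-hydroxy-6-methyl-7-oxo-6,7-dihydro-5H-cyclopenta[c]pyridine-5-carboxylate | CC[C@H](C)/C=C(C)/C=C/c1cc2c(cn1)C(=O)[C@@](C)(O)[C@H]2C(=O)OC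
F4 | step 11 | methyl (5S,6S)-3-[(1E,3E,5S)-3,5-dimethylhepta-1,3-dien-1-yl]-6-methyl-7-oxo-6-[(triethylsilyl)oxy]-6,7-dihydro-5H-cyclopenta[c]pyridine-5-carboxylate | CC[C@H](C)/C=C(C)/C=C/c1cc2c(cn1)C(=O)[C@@](C)(O[Si](CC)(CC)CC)[C@H]2C(=O)OC
F5 | step 11 | methyl (5R,6S)-3-[(1E,3E,5S)-3,5-dimethylhepta-1,3-dien-1-yl]-5-hydroxy-6-methyl-7-oxo-6-[(triethylsilyl)oxy]-6,7-dihydro-5H-cyclopenta[c]pyridine-5-carboxylate | CC[C@H](C)/C=C(C)/C=C/c1cc2c(cn1)C(=O)[C@@](C)(O[Si](CC)(CC)CC)[C@@]2(O)C(=O)OC
F6 | step 11 | methyl (5R,6S)-5-[(tert-butyldimethylsilyl)oxy]-3-[(1E,3E,5S)-3,5-dimethylhepta-1,3-dien-1-yl]-6-methyl-7-oxo-6-[(triethylsilyl)oxy]-6,7-dihydro-5H-cyclopenta[c]pyridine-5-carboxylate | CC[C@H](C)/C=C(C)/C=C/c1cc2c(cn1)C(=O)[C@@](C)(O[Si](CC)(CC)CC)[C@@]2(O[Si](C)(C)C(C)(C)C)C(=O)OC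
F7 | step 8 | 1-(6-chloro-4-methylpyridin-3-yl)-2-ethoxyprop-2-en-1-one | C=C(OCC)C(=O)c1cnc(Cl)cc1C
F8 | step 8 | 1-(6-chloro-4-methylpyridin-3-yl)-2,2-diethoxypropan-1-one | CCOC(C)(OCC)C(=O)c1cnc(Cl)cc1C
F9 | step 8 | tert-butyl 2-[2-chloro-5-(2,2-diethoxypropanoyl)pyridin-4-yl]acetate | CCOC(C)(OCC)C(=O)c1cnc(Cl)cc1CC(=O)OC(C)(C)C
F10 | step 8 | tert-butyl 2-[5-(2,2-diethoxypropanoyl)-2-[(1E,3E,5S)-3,5-dimethylhepta-1,3-dien-1-yl]pyridin-4-yl]acetate | CC[C@H](C)/C=C(C)/C=C/c1cc(CC(=O)OC(C)(C)C)c(cn1)C(=O)C(C)(OCC)OCC
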